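The question on the board: which way of running one charge gives the highest share of target among target, side product and trapped intermediate?

| setting | amber | violet | blue | green |
|---|---|---|---|---|
| starting material | 0.10 M | 0.10 M | 0.10 M | 0.10 M (fed, over 0.500 h) |
| partner | 2.50 equiv (fed, over 0.500 h) | 2.50 equiv | 2.50 equiv | 2.50 equiv |
| protic impurity | 0.100 M | 0.100 M | 0.100 M | 0.100 M |
| capture agent | 0.0300 M | 0.0300 M | 0.0300 M | 0.0300 M |
| time | 1.0 h |  | 1.0 h | 1.0 h |
| remark | a stirred flask in which partner is dosed at a steady rate over 0.500 h without added volume, worked up at 1.0 h | a single well-mixed tank run continuously and read at steady state, 1.0 h in it on average | everything together in a closed stirred flask, run for 1.0 h | a stirred flask in which starting material is dosed at a steady rate over 0.500 h without added volume, worked up at 1.0 h |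

1. the set-up with the highest share of target in all that became target or side product or trapped intermediate, at the outlet or at the end ("none" if the first two lie within 2 percentage points) (amber / violet / blue / green / none)
2. share of target in all that became target or side product or trapped intermediate, at the outlet or at the end, amber
3. share of target in all that became target or side product or trapped intermediate, at the outlet or at the end, violet
4. share of target in all that became target or side product or trapped intermediate, at the outlet or at the end, blue
5. share of target in all that became target or side product or trapped intermediate, at the outlet or at the end, green

    intermediate A ⇌ intermediate B (K1 = 32.2, k1 = 0.0849 min⁻¹)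
    starting material + protic impurity → quenched substrate (k2 = 0.425 L mol⁻¹ min⁻¹)
    starting material + partner ⇌ intermediate A (K3 = 4.6 L mol⁻¹, k3 = 0.0364 L mol⁻¹ min⁻¹)
    intermediate B → target (k4 = 0.00198 min⁻¹)
    starting material → side product (k5 = 0.00338 min⁻¹)
    capture agent + intermediate A → trapped intermediate (k6 = 0.434 L mol⁻¹ min⁻¹)

- the stated concentrations are those of everything mixed, before any reaction; amounts are the same in each set-up
- the feed brings no volume worth counting
- run time (amber): 1.0 h

Two colleagues argue it out. The first writes the balance of starting material, which is the limiting reagent against partner at 2.50 equiv. At the start of blue, protic impurity consumes it at 0.0425 min⁻¹ and partner at 0.00910 min⁻¹, a smaller rate, while the side step runs at 0.00338 min⁻¹. So partner receives 16.6 % of the early turnover. His view is that the share follows what gets through this gate. He therefore names blue, with partner at full strength from the first moment, then the dosed flasks, and last the tank, which works at outlet strength.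

The second answers that reaching intermediate B is not yet target. Intermediate B has a half-life of 5.8 h by its last step, longer than the 1.0 h of the run, so what counts is how long it is held. Let k be that step's constant, 0.00198 min⁻¹, and τ the mean time in violet, 1.0 h. In a steady tank, target leaves as fast as it forms, so target over τ equals k times intermediate B, and the ratio of the two is kτ = 11.9 %. This number, target standing per intermediate B standing, is the hold ratio h. In a closed flask where intermediate B climbs about evenly from nothing, its mean is half its final value, so h is about 5.94 %. By this estimate violet gets twice the target per intermediate B.

My own reckoning stops at that ratio. It gives no share and does not say how much intermediate B each set-up makes, so violet is my judgement, and I commit to no percentage.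

The forecast is the second chemist's number: violet wins, with 3.7 % for amber, 12.4 % for violet, 9.2 % for blue and 7 % for green. Its ground is this: “The slow last step (B to target) means target depends on how long B is held”.

The simulation gives 4.08 % for amber, 12.3 % for violet, 8.53 % for blue and 6.06 % for green, so violet stands highest.

At the end, amber holds 0.415 % of target on 8.22 % of intermediate B, a reading of h of 5.05 %, below the closed-flask estimate, and blue reads 6.91 %, above it. A flask like amber but with 0.25 M of starting material reads 4.94 %, from 1.15 % of target on 23.3 % of intermediate B. The first chemist's order stands among the flasks other than the tank: blue's share of 8.53 % lies above those of the dosed flasks, 6.06 % in green and 4.08 % in amber.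

(All constants belong to no real substance; the flask was simulated.)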